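The molecule is cut at the bond between C7 of the quinone methide bicycle and the methyl-bearing bridge carbon. The bridge carbon sits on C7' of the benzene ring of the dihydroisocoumarin, between the phenols O6'–H and O8'–H, so it is a latent ortho-quinone methide. C7 lies between C6–OH and C8=O and is the nucleophilic carbon of a vinylogous acid. In the last step a chiral phosphoric acid tautomerises the 7'-vinyl lactone to the ethylidene ortho-quinone methide and steers decarboxycitrinin onto one face. This joins the halves and sets the bridge stereocentre, with no atom lost and no protecting group left. Both partners come from one enantiopure dimethoxy lactone.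

Key step: step 11

Assumption: the sense of induction of the binaphthyl phosphoric acid cannot be read from the substrates. Because the step is under catalyst control, the enantiomer of the acid is chosen to deliver the (R)-configured bridge.
Remark: positions carry isochromene numbering (C1, O2, C3 to C8a), primed for the lactone half. The quinone methide half is drawn as its 6-hydroxy-8-oxo tautomer. The enantiopurity set in step 2 is meant to be raised by recrystallising the common lactone before the route divides.

Step 1
Reactants: 1 1-bromo-3,5-dimethoxybenzene; 2 (E)-prop-1-en-1-ylboronic acid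
Product: 3 1,3-dimethoxy-5-[(E)-prop-1-en-1-yl]benzene
Conditions: Pd(PPh3)4 (3 mol%), K2CO3, 1,4-dioxane–H2O, 85 °C
Reagents that add atoms: none
Why: Suzuki–Miyaura coupling of an unhindered aryl bromide with an (E)-alkenylboronic acid should proceed with retention of the alkene geometry.

Step 2
Reactants: 3 1,3-dimethoxy-5-[(E)-prop-1-en-1-yl]benzene
Product: 4 (2R,3R)-2-(3,5-dimethoxyphenyl)-3-methyloxirane
Conditions: Shi ketone (1,2:4,5-di-O-isopropylidene-β-D-erythro-hexo-2,3-diulo-2,6-pyranose, 30 mol%), KHSO5 (as 2KHSO5·KHSO4·K2SO4), K2CO3, Bu4NHSO4 (cat.), MeCN–CH2(OMe)2/aq. Na2B4O7 buffer (pH 10.5), 0 °C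
Reagents that add atoms: potassium peroxymonosulfate KHSO5, [K+].[O-]S(=O)(=O)OO
Why: In the Shi asymmetric epoxidation the dioxirane of the D-fructose-derived ketone meets trans-β-methylstyrenes through a spiro transition state on the face that gives the (R,R)-epoxide, so the catalyst sets both oxirane carbons while the basic buffer spares the benzylic epoxide.

Step 3
Reactants: 4 (2R,3R)-2-(3,5-dimethoxyphenyl)-3-methyloxirane
Product: 5 (2R,3S)-3-(3,5-dimethoxyphenyl)butan-2-ol
Conditions: Me2CuLi (from MeLi and CuI, 2 equiv), Et2O, −40 to 0 °C; aq. NH4Cl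
Reagents that add atoms: lithium dimethylcuprate (made in the flask from methyllithium and CuI), [Li+].C[Cu-]C
Why: Gilman cuprate opening of an aryl epoxide is an SN2 attack at the benzylic carbon with inversion (R becomes S) while the carbinol carbon keeps its R configuration, and both methoxy groups are meta to the reacting carbon, so no cation forms to erode the stereospecificity.

Step 4
Reactants: 5 (2R,3S)-3-(3,5-dimethoxyphenyl)butan-2-ol
Product: 6 (2R,3S)-3-(2,6-dibromo-3,5-dimethoxyphenyl)butan-2-ol
Conditions: NBS (2.1 equiv), MeCN, 0 °C to rt, dark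
Reagents that add atoms: N-bromosuccinimide, O=C1CCC(=O)N1Br
Why: Electrophilic aromatic bromination goes para to one methoxy group and ortho to the other, so the two positions flanking the side chain should react before the crowded position between the methoxy groups.

Step 5
Reactants: 6 (2R,3S)-3-(2,6-dibromo-3,5-dimethoxyphenyl)butan-2-ol
Product: 9 (3R,4S)-6,8-dimethoxy-3,4,5-trimethylisochroman-1-one, via monomethylated bromo alkoxide 7 (not isolated), via hydroxy acid 8 (not isolated)
Conditions: n-BuLi (2.1 equiv), THF, −78 °C; MeI (1.0 equiv), −78 °C; n-BuLi (1.2 equiv), −78 °C; CO2 (gas, excess), −78 to 0 °C; 2 M HCl, rt; recrystallisation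
Reagents that add atoms: iodomethane, CI; carbon dioxide, O=C=O
Why: In this iterative bromine–lithium exchange the two bromines are equivalent by rotation about the aryl–side-chain bond, so methylation followed by carboxylation cannot give regioisomers, and acidification closes the δ-lactone at the acyl–oxygen bond without touching C3 or C4.

Step 6
Reactants: 9 (3R,4S)-6,8-dimethoxy-3,4,5-trimethylisochroman-1-one
Product: 10 (3R,4S)-6,8-dihydroxy-3,4,5-trimethylisochroman-1-one
Conditions: BBr3 (3 equiv), CH2Cl2, −78 °C to rt; H2O
Reagents that add atoms: none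
Why: BBr3 cleavage of aryl methyl ethers is helped at O8 by chelation to the lactone carbonyl, and the lactone masks the secondary alcohol so that C3 cannot ionise.

Step 7
Reactants: 10 (3R,4S)-6,8-dihydroxy-3,4,5-trimethylisochroman-1-one
Product: 11 (3R,4S)-6,8-dihydroxy-7-iodo-3,4,5-trimethylisochroman-1-one
Conditions: NIS (1.05 equiv), MeCN, 0 °C
Reagents that add atoms: N-iodosuccinimide, O=C1CCC(=O)N1I
Why: Electrophilic aromatic iodination can only occur at C7, the one unsubstituted ring carbon, which both flanking phenols activate.

Step 8
Reactants: 11 (3R,4S)-6,8-dihydroxy-7-iodo-3,4,5-trimethylisochroman-1-one; 12 tributyl(vinyl)stannane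
Product: 13 (3R,4S)-6,8-dihydroxy-3,4,5-trimethyl-7-vinylisochroman-1-one
Conditions: Pd2(dba)3 (2.5 mol%), P(2-furyl)3 (10 mol%), BHT (trace), DMF, 45 °C
Reagents that add atoms: none
Why: The Stille coupling runs without base, so the free phenols and the lactone are tolerated, and the reactive aryl iodide allows a temperature low enough to keep the styrene from tautomerising.

Step 9
Reactants: 9 (3R,4S)-6,8-dimethoxy-3,4,5-trimethylisochroman-1-one
Product: 14 (3R,4S)-6,8-dimethoxy-3,4,5-trimethylisochroman-1-ol (mixture of C1 epimers)
Conditions: i-Bu2AlH (1.2 equiv), CH2Cl2, −78 °C; aq. potassium sodium tartrate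
Reagents that add atoms: none
Why: Partial reduction of a lactone with i-Bu2AlH stops at the aluminium lactolate at low temperature, and the methyl ethers keep it from collapsing to a reducible quinone methide.

Step 10
Reactants: 14 (3R,4S)-6,8-dimethoxy-3,4,5-trimethylisochroman-1-ol
Product: 15 decarboxycitrinin, (3R,4S)-6-hydroxy-3,4,5-trimethyl-3,4-dihydroisochromen-8-one
Conditions: BBr3 (4 equiv), CH2Cl2, −78 to 0 °C; ice-water
Reagents that add atoms: none
Why: BBr3 ionises the lactol to the 6,8-dimethoxyisochromenylium ion, bromide strips its O-methyl groups as from a vinylogous oxonium ion (Lewis acid ether cleavage), and the net loss of water leaves the neutral quinone methide with C3 and C4 untouched.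

Step 11
Reactants: 13 (3R,4S)-6,8-dihydroxy-3,4,5-trimethyl-7-vinylisochroman-1-one; 15 decarboxycitrinin
Product: 17 dicitrinone H, via ethylidene ortho-quinone methide 16 (not isolated)
Conditions: enantiopure 3,3'-bis(2,4,6-triisopropylphenyl)-1,1'-binaphthyl-2,2'-diyl hydrogen phosphate (10 mol%, whichever series gives 17), 4 Å molecular sieves, CH2Cl2, −20 °C to rt, 13 added slowly to 15 (1.5 equiv)
Reagents that add atoms: none
Why: The acid relays the proton of a flanking phenol (O6'–H or O8'–H) of 13 to the vinyl terminus, which unveils the (E)-ethylidene ortho-quinone methide 16 inside a hydrogen-bonded complex, and C7 of 15, the central carbon of the vinylogous acid O6–C6=C7–C8=O, adds to its exocyclic carbon while rearomatisation of the lactone-bearing ring drives the step. The closest known reaction type is the chiral phosphoric acid catalysed conjugate addition of cyclic 1,3-dicarbonyl enols and electron-rich arenes to ortho-quinone methides generated in situ from ortho-hydroxystyrenes or ortho-hydroxybenzyl alcohols. No ring is closed, and the low temperature should keep the adduct from cyclodehydrating to a xanthene-type pyran. The single new stereocentre, the bridge carbon, is controlled by the catalyst, whose P–OH binds the quinone methide oxygen and whose P=O binds C6–OH of 15 so that one face of the planar electrophile stays open; C3, C4, C3' and C4' are too remote to interfere, and binding through O6' or O8' leads to the same configuration because the two modes are related by a half turn about the C7'–bridge axis. The step needs C- over O-alkylation and attack at C7 only, which the substrates secure because the methyl groups on C5 and C5' block every other nucleophilic ring carbon and because O-adducts revert under the acid. Slow addition of 13 to an excess of 15 keeps 16 dilute, so its dimerisation with 13 and attack of the styrene terminus on the electrophilic C1 of 15 should stay behind.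

Compound list
1 | 1-bromo-3,5-dimethoxybenzene | COc1cc(Br)cc(OC)c1 | starting material
2 | (E)-prop-1-en-1-ylboronic acid | C/C=C/B(O)O | starting material
3 | 1,3-dimethoxy-5-[(E)-prop-1-en-1-yl]benzene | C/C=C/c1cc(OC)cc(OC)c1 | intermediate
4 | (2R,3R)-2-(3,5-dimethoxyphenyl)-3-methyloxirane | C[C@H]1O[C@@H]1c1cc(OC)cc(OC)c1 | intermediate
5 | (2R,3S)-3-(3,5-dimethoxyphenyl)butan-2-ol | O[C@H](C)[C@@H](C)c1cc(OC)cc(OC)c1 | intermediate
6 | (2R,3S)-3-(2,6-dibromo-3,5-dimethoxyphenyl)butan-2-ol | O[C@H](C)[C@@H](C)c1c(Br)c(OC)cc(OC)c1Br | intermediate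
7 | lithium (2R,3S)-3-(2-bromo-3,5-dimethoxy-6-methylphenyl)butan-2-olate | [Li+].[O-][C@H](C)[C@@H](C)c1c(Br)c(OC)cc(OC)c1C | intermediate
8 | 2-[(2S,3R)-3-hydroxybutan-2-yl]-4,6-dimethoxy-3-methylbenzoic acid | O[C@H](C)[C@@H](C)c1c(C)c(OC)cc(OC)c1C(=O)O | intermediate
9 | (3R,4S)-6,8-dimethoxy-3,4,5-trimethylisochroman-1-one | c1c(OC)c(C)c2c(c1OC)C(=O)O[C@H](C)[C@H]2C | intermediate
10 | (3R,4S)-6,8-dihydroxy-3,4,5-trimethylisochroman-1-one | c1c(O)c(C)c2c(c1O)C(=O)O[C@H](C)[C@H]2C | intermediate
11 | (3R,4S)-6,8-dihydroxy-7-iodo-3,4,5-trimethylisochroman-1-one | Ic1c(O)c(C)c2c(c1O)C(=O)O[C@H](C)[C@H]2C | intermediate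
12 | tributyl(vinyl)stannane | C=C[Sn](CCCC)(CCCC)CCCC | starting material
13 | (3R,4S)-6,8-dihydroxy-3,4,5-trimethyl-7-vinylisochroman-1-one | C=Cc1c(O)c(C)c2c(c1O)C(=O)O[C@H](C)[C@H]2C | intermediate
14 | (3R,4S)-6,8-dimethoxy-3,4,5-trimethylisochroman-1-ol, mixture of C1 epimers | c1c(OC)c(C)c2c(c1OC)C(O)O[C@H](C)[C@H]2C | intermediate
15 | decarboxycitrinin, (3R,4S)-6-hydroxy-3,4,5-trimethyl-3,4-dihydroisochromen-8-one | CC1=C2C(=CO[C@H](C)[C@H]2C)C(=O)C=C1O | intermediate
16 | (3R,4S,7E)-7-ethylidene-8-hydroxy-3,4,5-trimethyl-3,4-dihydroisochromene-1,6(7H)-dione | C/C=C1/C(=O)C(C)=C2C(=C1O)C(=O)O[C@H](C)[C@H]2C | intermediate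
17 | dicitrinone H, (3R,4S)-7-{(1R)-1-[(3R,4S)-6-hydroxy-3,4,5-trimethyl-8-oxo-3,4-dihydroisochromen-7-yl]ethyl}-6,8-dihydroxy-3,4,5-trimethylisochroman-1-one | CC1=C2C(=CO[C@H](C)[C@H]2C)C(=O)C([C@H](C)c2c(O)c(C)c3c(c2O)C(=O)O[C@H](C)[C@H]3C)=C1O | target

Total step count: 11. Longest linear sequence: 9 steps (steps 1 to 8, then step 11). The other branch runs through steps 1 to 5, 9, 10 and 11.

Steps most likely to fail

Step 11. The proton relay to the vinyl group may be slow. Facial discrimination may be weak at a bridge carbon flanked by four ortho oxygens. The nucleophile may also be consumed through its own electrophilic C1, by self-condensation or by capture of the styrene terminus. The fallback sets out from 15 and moves the quinone methide oxidation level to the very end. NaBH4 in MeOH at 0 °C should add hydride to C1 and give (3R,4S)-3,4,5-trimethylisochroman-6,8-diol F1, a plain resorcinol without an electrophilic site. Friedel–Crafts alkylation of its only free ring carbon with 13 under the same chiral acid (enantiomer selected for F2; again through 16) should give (3R,4S)-7-{(1S)-1-[(3R,4S)-6,8-dihydroxy-3,4,5-trimethylisochroman-7-yl]ethyl}-6,8-dihydroxy-3,4,5-trimethylisochroman-1-one F2. Its bridge has the same spatial arrangement as the target; only the descriptor changes. DDQ (1 equiv, 1,4-dioxane, rt) then abstracts hydride from the ether carbon C1, which is stereoelectronically aligned, unlike the twisted bridge C–H. This returns to the route at 17.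

Step 8. Iodine may be lost by protodemetalation at the doubly ortho-hydroxylated arylpalladium stage, and the styrene may oligomerise on warming. The fallback sets out from 10 and replaces cross-coupling by carbonyl olefination. Casnati–Skattebøl ortho-formylation (MgCl2, Et3N, paraformaldehyde, MeCN, reflux) at the only free position should give (3R,4S)-6,8-dihydroxy-3,4,5-trimethyl-1-oxoisochroman-7-carbaldehyde F3. Wittig methylenation (MePPh3Br, KOt-Bu in excess to cover both phenols, THF, 0 °C), the usual entry to ortho-hydroxystyrenes, comes back at 13.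

Step 5. The first stage may give incomplete or double exchange. The alkoxide may be O-methylated, and the aryllithium may be butylated by 1-bromobutane if the temperature drifts. The fallback sets out from 6 and separates the two events by mechanism. A single bromine–lithium exchange (n-BuLi, 2.1 equiv, THF, −78 °C), CO2 and acid should give (3R,4S)-5-bromo-6,8-dimethoxy-3,4-dimethylisochroman-1-one F4. The methyl group is then brought in by Suzuki–Miyaura coupling (MeB(OH)2, Pd(OAc)2, 2-dicyclohexylphosphino-2',6'-dimethoxybiphenyl, K3PO4, toluene, 100 °C), which comes back at 9.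

Further compounds
F1 | step 11 | (3R,4S)-3,4,5-trimethylisochroman-6,8-diol | c1c(O)c(C)c2c(c1O)CO[C@H](C)[C@H]2C
F2 | step 11 | (3R,4S)-7-{(1S)-1-[(3R,4S)-6,8-dihydroxy-3,4,5-trimethylisochroman-7-yl]ethyl}-6,8-dihydroxy-3,4,5-trimethylisochroman-1-one | Oc1c(C)c2c(c(O)c1[C@H](C)c1c(O)c(C)c3c(c1O)C(=O)O[C@H](C)[C@H]3C)CO[C@H](C)[C@H]2C
F3 | step 8 | (3R,4S)-6,8-dihydroxy-3,4,5-trimethyl-1-oxoisochroman-7-carbaldehyde | O=Cc1c(O)c(C)c2c(c1O)C(=O)O[C@H](C)[C@H]2C
F4 | step 5 | (3R,4S)-5-bromo-6,8-dimethoxy-3,4-dimethylisochroman-1-one | c1c(OC)c(Br)c2c(c1OC)C(=O)O[C@H](C)[C@H]2C
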